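## Structural features

The target 11 is a 2,4,5-trialkyl-1H-imidazole: C2 carries a 4-acetoxybutyl chain, C4 a 2-(3,4-dimethoxyphenyl)ethyl chain and C5 a methyl group, while N1–H is free and exchanges rapidly with N3. The imidazole and the veratrole ring are not fused but joined by an unfunctionalised CH2–CH2 bridge, and the molecule has no stereocentre. The fragile groups are the primary acetate (cleaved by ammonia, amines, alkoxide and hot aqueous base), the electron-rich dimethoxyarene (electrophilic halogenation, oxidants) and the basic, nucleophilic imidazole itself. The real difficulty is the ring: all three ring carbons bear different unactivated alkyl groups, and C4 and C5 differ only as CH2CH2Ar against CH3. Any carbonyl-condensation route therefore needs a regiodefined, vicinally difunctionalised five-carbon chain, which cannot be made by direct functionalisation of a ketone with two competing α-methylene groups. The feature that the key step exploits is the C5–CH3 pair next to N1: ring atom C5 and its methyl carbon are read as the two carbons of a terminal alkyne, and C4 as the propargylic carbon that already carries N3. An alkyne has exactly the oxidation level that C5 needs, so N1–C5 closure by 5-exo-dig hydroamination followed by a proton shift delivers the aromatic ring without an oxidant, a leaving group or a carbonyl partner. In one sentence: the imidazole ring is closed by addition of an amidine nitrogen across the terminal alkyne of the N-propargylamidinium salt 9, the alkyne terminus ending as the C5 methyl group.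

## Logic of the disconnections

11 is traced to 10 by returning one hydrogen of the C5 methyl group to C4, and 10 to 9 by cutting the N1–C5 bond. The cut is made there because it turns the aromatic ring into an open chain whose C5 and methyl carbon are an alkyne, which removes every carbonyl group from the ring synthesis. The gain is that ring, oxidation level and all three substituents arrive in one operation. The demand on the forward step is a 5-exo-dig closure in preference to 6-endo, followed by a proton shift, under conditions that leave the acetate alone.

9 is cut at the C2–N3 bond into 8 and 3. This is the convergent cut: it separates the C2 chain from the C4/C5 unit and makes the C4/C5 pattern a property of 8 alone. The demand is an amidination that is faster than aminolysis of the acetate and that can be run in the same flask as the ring closure.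

8 is traced through 7 and 6 to 4 and 5. The bond cut is the C–C bond between the carbinamine carbon and the alkyne (the later C4–C5 ring bond), and the C=N bond of 6 is cut back to 4 and 5. This reduces the C4/C5 unit to 4, 5 and an ethynyl Grignard reagent, and places nitrogen on the correct carbon by construction. The demand is 1,2-addition of an acetylide to an enolisable imine in preference to α-deprotonation; the new stereocentre needs no control because it is erased later.

3 is traced to 2 by cutting the imidate C–O bond and removing HCl, and 2 to 1 by cutting the acetate C–O bond; 1 is purchasable. The demand is that the acetate survives anhydrous hydrogen chloride in the presence of one equivalent of ethanol.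

## Other disconnections considered

Alternative 1: The first plan to come to mind cuts all four ring C–N bonds in a Debus–Radziszewski condensation of 5-(3,4-dimethoxyphenyl)pentane-2,3-dione A1 with 5-oxopentyl acetate A2 and ammonium acetate. A1 is exactly the regiodefined, vicinally dioxygenated chain that is the real problem, so the difficulty is only moved into a separate multistep synthesis. A2 is an enolisable aliphatic aldehyde and A1 an enolisable aliphatic diketone, which is the weakest case of this condensation, since aldol and oxazole-forming pathways compete. Hot ammonium acetate also exposes the acetate to aminolysis. The chosen plan needs no dicarbonyl compound and no ammonia.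

Alternative 2: The side chain is attached to a finished imidazole by cutting the bond between C4 and the bridge. The forward key step is a Sonogashira coupling of 4-(4-iodo-5-methyl-1H-imidazol-2-yl)butyl acetate A3 with 4-ethynyl-1,2-dimethoxybenzene A4, which would give 4-{4-[(3,4-dimethoxyphenyl)ethynyl]-5-methyl-1H-imidazol-2-yl}butyl acetate A5. Hydrogenation of A5 would then give 11. This does not address the ring at all: A3 still has to be built by a ring synthesis and then iodinated. A3 is an electron-rich, catalyst-binding N–H iodoimidazole that would probably need N-protection before it couples with A4, and the alkyne of A5 costs a further reduction step. The step count is clearly higher than in the chosen plan, where the saturated bridge is present from the start.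

Alternative 3: The C4–C5 bond is cut in a thiazolium-carbene-catalysed aza-benzoin addition. 5-Amino-5-oxopentyl acetate A6 would be condensed with acetaldehyde and p-toluenesulfinic acid to the α-amido sulfone 5-{[1-(4-methylbenzenesulfonyl)ethyl]amino}-5-oxopentyl acetate A7. Base would release from A7 the N-acylimine 5-[(E)-ethylideneamino]-5-oxopentyl acetate A8. Aldehyde 4 would add to A8 as an acyl-anion equivalent and give 5-{[5-(3,4-dimethoxyphenyl)-3-oxopentan-2-yl]amino}-5-oxopentyl acetate A9, which is then closed to 11 with ammonium acetate. A8 carries α-hydrogens and can lose its electrophilicity by imine-to-enamide tautomerisation, and the aliphatic donor 4 can undergo self-acyloin and aldol reactions. The C–C step delivers only the acyclic precursor A9, so a separate closure in hot ammonium acetate and acetic acid remains, with the acetate again exposed to ammonia. Starting from A6, the step count is no lower, and the chosen plan closes the ring in the key step itself.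

Key step: step 6

Remark on the chemistry: 1, 4 and 5 are taken as purchasable. Because 11 is achiral and its N1–H and N3–H tautomers interconvert, racemic 5 is used and the configuration at the carbinamine carbon of 7 to 10 is left undefined.

## Steps

Step 1
Reactants: 1 5-bromopentanenitrile
Product: 2 4-cyanobutyl acetate
Conditions: KOAc (1.5 equiv), DMF, 80 °C
Reagents that add atoms: potassium acetate, CC(=O)[O-].[K+]
Why: SN2 displacement of an unhindered primary bromide by acetate in a dipolar aprotic solvent (carboxylate alkylation); the nitrile is inert and elimination is not competitive with this weakly basic nucleophile.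

Step 2
Reactants: 2 4-cyanobutyl acetate
Product: 3 ethyl 5-acetoxypentanimidate hydrochloride
Conditions: HCl (g), EtOH (1.1 equiv), Et2O, 0 °C to 4 °C
Reagents that add atoms: ethanol, CCO; hydrogen chloride, Cl
Why: Pinner reaction: the N-protonated nitrile is trapped by ethanol and the imidate salt should crystallise from ether. Only one equivalent of alcohol at low temperature is used so that acid-catalysed exchange of the acetate stays slow relative to imidate formation.

Step 3
Reactants: 4 3-(3,4-dimethoxyphenyl)propanal; 5 racemic 2-methylpropane-2-sulfinamide
Product: 6 (E)-N-[3-(3,4-dimethoxyphenyl)propylidene]-2-methylpropane-2-sulfinamide (racemic at sulfur)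
Conditions: CuSO4 (anhydrous, 2 equiv), CH2Cl2, 23 °C
Reagents that add atoms: none
Why: Lewis-acid-assisted, water-scavenged condensation of a sulfinamide with an aldehyde, which is mild enough for enolisable aldehydes and should give the E aldimine. The sulfinyl group makes the imine of an enolisable aldehyde isolable and electrophilic, and the racemic reagent suffices because no stereocentre survives in 11.

Step 4
Reactants: 6 (E)-N-[3-(3,4-dimethoxyphenyl)propylidene]-2-methylpropane-2-sulfinamide
Product: 7 N-[5-(3,4-dimethoxyphenyl)pent-1-yn-3-yl]-2-methylpropane-2-sulfinamide (mixture of diastereomers, each racemic)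
Conditions: HC≡CMgBr (0.5 M in THF, 2 equiv), CH2Cl2, −78 °C to 0 °C; then aq. NH4Cl
Reagents that add atoms: ethynylmagnesium bromide, C#C[Mg]Br
Why: 1,2-addition of an alkynyl Grignard reagent to an N-sulfinyl aldimine, which forms the later C4–C5 bond; the sulfinyl group activates the C=N bond and the resulting sulfinamide anion cannot add a second time. The new carbinamine stereocentre is formed without control, which is acceptable because step 6 erases it.

Step 5
Reactants: 7 N-[5-(3,4-dimethoxyphenyl)pent-1-yn-3-yl]-2-methylpropane-2-sulfinamide
Product: 8 5-(3,4-dimethoxyphenyl)pent-1-yn-3-amine (racemic, free base)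
Conditions: HCl (4 M in dioxane, 2.5 equiv), MeOH, 0 °C to 23 °C; then aq. NaOH, extraction into CH2Cl2
Reagents that add atoms: none
Why: Acidolysis of the N–S bond of a tert-butanesulfinamide, with methanol trapping the sulfinyl fragment as its methyl ester. The aryl methyl ethers and the terminal alkyne are inert to anhydrous HCl at this temperature, and the basic work-up delivers the free primary propargylic amine.

Step 6
Reactants: 8 5-(3,4-dimethoxyphenyl)pent-1-yn-3-amine; 3 ethyl 5-acetoxypentanimidate hydrochloride
Product: 11 O-acetylcypholophine [4-{4-[2-(3,4-dimethoxyphenyl)ethyl]-5-methyl-1H-imidazol-2-yl}butyl acetate], via amidinium chloride 9 (not isolated), via 5-methylidene-imidazoline 10 (not isolated)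
Conditions: MeCN, 23 °C; evaporate; then Cs2CO3 (2 equiv), DMSO, 80 °C
Reagents that add atoms: none
Why: The free amine of 8 adds to the protonated imidate carbon of 3 and ethanol is expelled (Pinner amidine synthesis), which forms the C2–N3 bond and gives 9 at a temperature where the acetate should not be aminolysed; the liberated ethanol is removed with the solvent before base is added. Carbonate then liberates the amidine, whose unsubstituted nitrogen adds to the internal alkyne carbon and forms N1–C5; this closes the imidazole ring in the 5-exo-dig mode, either directly or after base-mediated propargyl-to-allenyl isomerisation and attack on the central allene carbon, and both paths end at 10. A base-mediated 1,3-proton shift from C4–H to the exocyclic methylene then aromatises 10 to 11, so that the alkyne terminus becomes the C5 methyl group and no oxidant or leaving group is needed. The closest known reaction type is the base- or π-acid-promoted cycloisomerisation of N-propargylamidines to 4(5)-methylimidazoles, the same closure that converts N-propargyl-2-aminopyridines into imidazo[1,2-a]pyridines. No stereocentre is created for the target, because the C4 centre of 8, 9 and 10 is erased in the aromatisation. The selectivity needed is 5-exo against 6-endo closure (a dihydropyrimidine); the terminal alkyne secures it, because the internal carbon is the electrophilic site in both the alkyne and the allene manifold and because only the five-membered product can aromatise and so drain the equilibria. The C4/C5 substitution pattern is not decided in this step at all, since the C4–N3 bond is already present in 8.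

## Compound list

1 | 5-bromopentanenitrile | N#CCCCCBr | starting material
2 | 4-cyanobutyl acetate | CC(=O)OCCCCC#N | intermediate
3 | ethyl 5-acetoxypentanimidate hydrochloride (5-ethoxy-5-iminopentyl acetate hydrochloride) | CCOC(=[NH2+])CCCCOC(C)=O.[Cl-] | intermediate
4 | 3-(3,4-dimethoxyphenyl)propanal | COc1ccc(CCC=O)cc1OC | starting material
5 | 2-methylpropane-2-sulfinamide (racemic) | CC(C)(C)S(N)=O | starting material
6 | (E)-N-[3-(3,4-dimethoxyphenyl)propylidene]-2-methylpropane-2-sulfinamide (racemic at sulfur) | COc1ccc(CC/C=N/S(=O)C(C)(C)C)cc1OC | intermediate
7 | N-[5-(3,4-dimethoxyphenyl)pent-1-yn-3-yl]-2-methylpropane-2-sulfinamide (mixture of diastereomers, each racemic) | COc1ccc(CCC(C#C)NS(=O)C(C)(C)C)cc1OC | intermediate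
8 | 5-(3,4-dimethoxyphenyl)pent-1-yn-3-amine (racemic) | COc1ccc(CCC(N)C#C)cc1OC | intermediate
9 | 5-{[5-(3,4-dimethoxyphenyl)pent-1-yn-3-yl]amino}-5-iminopentyl acetate hydrochloride (racemic; not isolated) | COc1ccc(CCC(C#C)NC(=[NH2+])CCCCOC(C)=O)cc1OC.[Cl-] | intermediate
10 | 4-{4-[2-(3,4-dimethoxyphenyl)ethyl]-5-methylidene-4,5-dihydro-1H-imidazol-2-yl}butyl acetate (racemic; not isolated) | COc1ccc(CCC2N=C(CCCCOC(C)=O)NC2=C)cc1OC | intermediate
11 | O-acetylcypholophine, 4-{4-[2-(3,4-dimethoxyphenyl)ethyl]-5-methyl-1H-imidazol-2-yl}butyl acetate | COc1ccc(CCc2nc(CCCCOC(C)=O)[nH]c2C)cc1OC | target

## Step count and least certain steps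

Total step count: 6. Longest linear sequence: 4 steps (steps 3, 4, 5 and 6, from 4); the second branch (steps 1 and 2) joins in step 6.

Step 6 (key step). Three processes could go wrong. The amidination at the α-branched amine may be slow, which would let the imidate salt collapse thermally to the primary amide. The hot carbonate stage may remove the acetyl group through adventitious water or transfer it to the strongly nucleophilic amidine. The proton shift that aromatises 10 may stall if the medium is not basic enough. Fallback, setting out from 8 and coming back at 11: 8 would be taken up as its hydrochloride in aqueous methanol and the alkyne hydrated in the Markovnikov sense (HCl 1.1 equiv, HgO 5 mol %, H2SO4 10 mol %, 60 °C) to give 3-amino-5-(3,4-dimethoxyphenyl)pentan-2-one hydrochloride F1. F1 would then be condensed with 3 (KOAc 2 equiv, MeCN, 23 °C to 60 °C) in the classical α-amino ketone–imidate imidazole synthesis, in which amidine formation is followed by cyclodehydration onto the ketone and gives 11 directly. The acetate buffer releases the amine of F1 only gradually, which limits self-condensation of the free α-amino ketone. This replaces alkyne hydroamination by carbonyl condensation and avoids the strongly basic stage.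

Step 2. Acid-catalysed exchange of the acetyl group with ethanol may compete with the slow Pinner addition to an aliphatic nitrile, and traces of moisture would hydrolyse the imidate salt to the ester. Fallback, setting out from 2 and coming back at 10: the nitrile would be thionated without alcohol ((EtO)2P(S)SH, H2O, 60 °C) to 5-amino-5-sulfanylidenepentyl acetate F2. S-Methylation (MeI, acetone, 23 °C) would give methyl 5-acetoxypentanimidothioate hydroiodide F3. F3 would react with 8 in MeCN, with loss of methanethiol, to give 5-{[5-(3,4-dimethoxyphenyl)pent-1-yn-3-yl]amino}-5-iminopentyl acetate hydroiodide F4. Treatment of F4 with Cs2CO3 in DMSO as in step 6 would then lead to 10, which aromatises to 11 in the same flask.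

Step 4. The basic acetylide may deprotonate the enolisable sulfinyl imine at its α-carbon instead of adding, which would return the imine or lead to self-condensation; a bis-magnesium acetylide formed by disproportionation could also add twice. Fallback, setting out from 4 and coming back at 8: ethynylmagnesium bromide would be added to the aldehyde itself (THF, −78 °C), where 1,2-addition is much faster than enolisation, to give 5-(3,4-dimethoxyphenyl)pent-1-yn-3-ol F5. A Mitsunobu reaction with phthalimide (PPh3, DIAD, THF, 0 °C to 23 °C) would give 2-[5-(3,4-dimethoxyphenyl)pent-1-yn-3-yl]isoindoline-1,3-dione F6. Hydrazinolysis of F6 (N2H4·H2O, EtOH, 60 °C) would then release 8, so that steps 3 to 5 are bypassed.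

## Further compounds

F1 | step 6 | 3-amino-5-(3,4-dimethoxyphenyl)pentan-2-one hydrochloride (racemic) | COc1ccc(CCC([NH3+])C(C)=O)cc1OC.[Cl-]
F2 | step 2 | 5-amino-5-sulfanylidenepentyl acetate | CC(=O)OCCCCC(N)=S
F3 | step 2 | methyl 5-acetoxypentanimidothioate hydroiodide | CSC(=[NH2+])CCCCOC(C)=O.[I-]
F4 | step 2 | 5-{[5-(3,4-dimethoxyphenyl)pent-1-yn-3-yl]amino}-5-iminopentyl acetate hydroiodide (racemic) | COc1ccc(CCC(C#C)NC(=[NH2+])CCCCOC(C)=O)cc1OC.[I-]
F5 | step 4 | 5-(3,4-dimethoxyphenyl)pent-1-yn-3-ol (racemic) | COc1ccc(CCC(O)C#C)cc1OC
F6 | step 4 | 2-[5-(3,4-dimethoxyphenyl)pent-1-yn-3-yl]isoindoline-1,3-dione (racemic) | COc1ccc(CCC(C#C)N2C(=O)c3ccccc3C2=O)cc1OC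
A1 | alternative 1 | 5-(3,4-dimethoxyphenyl)pentane-2,3-dione | COc1ccc(CCC(=O)C(C)=O)cc1OC
A2 | alternative 1 | 5-oxopentyl acetate | CC(=O)OCCCCC=O
A3 | alternative 2 | 4-(4-iodo-5-methyl-1H-imidazol-2-yl)butyl acetate | CC(=O)OCCCCc1nc(I)c(C)[nH]1
A4 | alternative 2 | 4-ethynyl-1,2-dimethoxybenzene | COc1ccc(C#C)cc1OC
A5 | alternative 2 | 4-{4-[(3,4-dimethoxyphenyl)ethynyl]-5-methyl-1H-imidazol-2-yl}butyl acetate | COc1ccc(C#Cc2nc(CCCCOC(C)=O)[nH]c2C)cc1OC
A6 | alternative 3 | 5-amino-5-oxopentyl acetate | CC(=O)OCCCCC(N)=O
A7 | alternative 3 | 5-{[1-(4-methylbenzenesulfonyl)ethyl]amino}-5-oxopentyl acetate (racemic) | CC(=O)OCCCCC(=O)NC(C)S(=O)(=O)c1ccc(C)cc1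
A8 | alternative 3 | 5-[(E)-ethylideneamino]-5-oxopentyl acetate | CC(=O)OCCCCC(=O)/N=C/C
A9 | alternative 3 | 5-{[5-(3,4-dimethoxyphenyl)-3-oxopentan-2-yl]amino}-5-oxopentyl acetate (racemic) | COc1ccc(CCC(=O)C(C)NC(=O)CCCCOC(C)=O)cc1OC
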